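The flavone is cut across ring C at C3–C4 and O1–C2, giving pentamethoxybenzoyl chloride and a 3-acetoxy-4-methoxyphenylacetylene. One SnCl4-promoted operation acylates the terminal alkyne carbon and lets an ortho methoxy oxygen capture the resulting C2 cation, closing the pyranone with loss of chloromethane. The step exploits two features: ring A bears five contiguous oxygens (O1 at C8a plus the methoxy groups on C8, C7, C6 and C5), so either ortho methoxy of the symmetric aroyl unit can become O1, and the 4'-methoxy group on ring B lies para to C1', stabilising charge at C2. Acetate masks the 3'-hydroxyl and is removed last.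

Key step: step 7

Assumption: 1,2,3,5-tetramethoxybenzene, isovanillin and the Ohira–Bestmann reagent are taken as catalogue chemicals; the target is achiral, so no stereocentre has to be set.

**Route**

Step 1
Reactants: 1 1,2,3,5-tetramethoxybenzene
Product: 4 2,3,4,6-tetramethoxyphenol, via aryllithium 2 (not isolated), via lithium aryltrimethoxyborate 3 (not isolated)
Conditions: n-BuLi, TMEDA, THF, 0 °C; B(OMe)3, −78 °C → rt; AcOH, 30% aq. H2O2, 0 °C → rt
Reagents that add atoms: hydrogen peroxide, OO (oxygen of the phenol); for intermediates 2 and 3 only: n-butyllithium, [Li]CCCC; trimethyl borate, COB(OC)OC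
Why: Directed ortho-metalation should give a single aryllithium because the two ring hydrogens of 1 are equivalent and each is flanked by two methoxy groups; borylation and peroxide oxidation of the aryl boron species (carbon-to-oxygen 1,2-shift) then deliver the phenol.

Step 2
Reactants: 4 2,3,4,6-tetramethoxyphenol
Product: 5 pentamethoxybenzene
Conditions: MeI, K2CO3, DMF, rt
Reagents that add atoms: iodomethane, CI
Why: Williamson O-methylation of the phenoxide should proceed cleanly, since the molecule has no other nucleophilic site.

Step 3
Reactants: 5 pentamethoxybenzene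
Product: 7 2,3,4,5,6-pentamethoxybenzoic acid, via aryllithium 6 (not isolated)
Conditions: n-BuLi, TMEDA, THF, 0 °C → rt; CO2 (g), −78 °C → rt; aq. HCl
Reagents that add atoms: carbon dioxide, O=C=O; for intermediate 6 only: n-butyllithium, [Li]CCCC
Why: Directed ortho-lithiation can only occur at the single ring C–H, which lies between two methoxy groups, and carboxylation of the aryllithium with CO2 gives the benzoic acid after acidification.

Step 4
Reactants: 7 2,3,4,5,6-pentamethoxybenzoic acid
Product: 8 2,3,4,5,6-pentamethoxybenzoyl chloride
Conditions: (COCl)2, DMF (cat.), CH2Cl2, 0 °C → rt; evaporate, use crude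
Reagents that add atoms: oxalyl chloride, O=C(Cl)C(=O)Cl
Why: Acid chloride formation through the catalytic chloroiminium (Vilsmeier-type) species runs under near-neutral conditions that leave aryl methyl ethers untouched, and all by-products are volatile.

Step 5
Reactants: 9 isovanillin
Product: 10 5-ethynyl-2-methoxyphenol
Conditions: dimethyl (1-diazo-2-oxopropyl)phosphonate, K2CO3 (3 equiv), MeOH, 0 °C → rt; aq. NH4Cl
Reagents that add atoms: dimethyl (1-diazo-2-oxopropyl)phosphonate (Ohira–Bestmann reagent), COP(=O)(OC)C(=[N+]=[N-])C(C)=O
Why: Seyferth–Gilbert homologation in its Ohira–Bestmann form should convert the aldehyde into the terminal alkyne (Horner–Wadsworth–Emmons-type olefination, loss of N2, 1,2-hydride shift); the phenoxide is meta to the formyl group and so does not deactivate it, and extra K2CO3 covers the acidic phenol.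

Step 6
Reactants: 10 5-ethynyl-2-methoxyphenol
Product: 11 5-ethynyl-2-methoxyphenyl acetate
Conditions: Ac2O, pyridine, DMAP (cat.), CH2Cl2, 0 °C → rt
Reagents that add atoms: acetic anhydride, CC(=O)OC(C)=O
Why: DMAP-catalysed O-acetylation of the phenol (nucleophilic acyl substitution) should be clean; the acetate is chosen because it prevents O-aroylation by 8, tempers ring B against Friedel–Crafts attack, resists SnCl4 at low temperature better than silyl or benzyl ethers, and leaves under mild methanolysis.

Step 7
Reactants: 8 2,3,4,5,6-pentamethoxybenzoyl chloride; 11 5-ethynyl-2-methoxyphenyl acetate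
Product: 13 3'-O-acetyl-3'-demethylnobiletin, via O-methyl oxonium chloride 12 (not isolated)
Conditions: SnCl4 (2 equiv), CH2Cl2, −20 °C → rt; aq. NaHCO3
Reagents that add atoms: none
Why: SnCl4 should ionise the di-ortho-substituted acid chloride 8 to a hindered, donor-stabilised acylium ion that adds to the terminal carbon of alkyne 11 (new C3–C4 bond), leaving a linear vinyl cation at C2 that is benzylic to ring B and stabilised by the para 4'-methoxy group. An ortho methoxy oxygen of the aroyl ring then attacks this cation (new O1–C2 bond) in a 6-endo closure onto the digonal carbon, so that the former triple bond ends inside ring C as C2=C3 and the ring is formed as the O-methyl oxonium ion 12; chloride removes the oxonium methyl group by SN2 displacement, releasing chloromethane and flavone 13. The closest known reaction type is the Lewis acid promoted domino Friedel–Crafts acylation of alkynes with 2-methoxybenzoyl chlorides followed by demethylative annulation to chromones. No stereocentre is created. Regioselectivity (acyl on the terminal carbon) follows from the aryl-stabilised cation, and the two ortho methoxy groups of 8 are equivalent by symmetry, so only one flavone can form. Chemoselectivity rests on the mild Lewis acid and low temperature, which should spare the peri C5 methoxy group and the ester, and on the acetate, which blocks O-aroylation and lowers the nucleophilicity of ring B.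

Step 8
Reactants: 13 3'-O-acetyl-3'-demethylnobiletin
Product: 14 3'-demethylnobiletin
Conditions: K2CO3 (0.3 equiv), MeOH/THF, 0 °C → rt; aq. NH4Cl
Reagents that add atoms: none
Why: Base-catalysed transesterification (Zemplén-type methanolysis) should cleave the aryl acetate selectively, since the aryl methyl ethers and the pyranone ring are inert to catalytic K2CO3 in methanol at room temperature.

**Compound list**

1 | 1,2,3,5-tetramethoxybenzene | COc1cc(OC)cc(OC)c1OC | starting material
2 | 2,3,4,6-tetramethoxyphenyllithium | [Li]c1c(OC)cc(OC)c(OC)c1OC | intermediate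
3 | lithium trimethoxy(2,3,4,6-tetramethoxyphenyl)borate | [Li+].CO[B-](OC)(OC)c1c(OC)cc(OC)c(OC)c1OC | intermediate
4 | 2,3,4,6-tetramethoxyphenol | COc1cc(OC)c(OC)c(OC)c1O | intermediate
5 | pentamethoxybenzene | COc1cc(OC)c(OC)c(OC)c1OC | intermediate
6 | pentamethoxyphenyllithium | [Li]c1c(OC)c(OC)c(OC)c(OC)c1OC | intermediate
7 | 2,3,4,5,6-pentamethoxybenzoic acid | COc1c(OC)c(OC)c(C(=O)O)c(OC)c1OC | intermediate
8 | 2,3,4,5,6-pentamethoxybenzoyl chloride | COc1c(OC)c(OC)c(C(=O)Cl)c(OC)c1OC | intermediate
9 | isovanillin (3-hydroxy-4-methoxybenzaldehyde) | COc1ccc(C=O)cc1O | starting material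
10 | 5-ethynyl-2-methoxyphenol | COc1ccc(C#C)cc1O | intermediate
11 | 5-ethynyl-2-methoxyphenyl acetate | CC(=O)Oc1cc(C#C)ccc1OC | intermediate
12 | 2-(3-acetoxy-4-methoxyphenyl)-5,6,7,8-tetramethoxy-1-methyl-4-oxo-4H-chromen-1-ium chloride (O1-methyl oxonium ion; counter-ion in the flask SnCl5−, written as chloride) | COc1ccc(cc1OC(C)=O)C1=CC(=O)c2c(OC)c(OC)c(OC)c(OC)c2[O+]1C.[Cl-] | intermediate
13 | 3'-O-acetyl-3'-demethylnobiletin (2-methoxy-5-(5,6,7,8-tetramethoxy-4-oxo-4H-chromen-2-yl)phenyl acetate) | COc1ccc(-c2cc(=O)c3c(OC)c(OC)c(OC)c(OC)c3o2)cc1OC(C)=O | intermediate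
14 | 3'-demethylnobiletin (2-(3-hydroxy-4-methoxyphenyl)-5,6,7,8-tetramethoxy-4H-chromen-4-one) | COc1ccc(-c2cc(=O)c3c(OC)c(OC)c(OC)c(OC)c3o2)cc1O | target

**Step count**

Total step count: 8.
Longest linear sequence: 6 steps (steps 1, 2, 3, 4, 7, 8); steps 5 and 6 form the second branch.

**Steps most likely to fail**

Step 7. Chloride may capture the vinyl cation faster than the ortho methoxy oxygen, so that the sequence stalls before ring closure. The Lewis acid may also cleave the chelated C5 methoxy group or the acetate once the chromone carbonyl is present. The fallback sets out from 8 and 11 and separates the two bond formations without a strong Lewis acid. A copper-cocatalysed acyl Sonogashira coupling (PdCl2(PPh3)2, CuI, Et3N, THF, rt) should give the ynone 2-methoxy-5-[3-oxo-3-(2,3,4,5,6-pentamethoxyphenyl)prop-1-yn-1-yl]phenyl acetate F1. Iodine monochloride (CH2Cl2, −78 °C) should then trigger iodocyclisation with loss of the ortho methyl group, giving the 3-iodoflavone 2-(3-acetoxy-4-methoxyphenyl)-3-iodo-5,6,7,8-tetramethoxy-4H-chromen-4-one F2. Palladium-catalysed formate reduction (Pd(OAc)2, PPh3, HCO2H, Et3N, DMF, 60 °C) should remove the iodine and bring the route back at 13.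

Step 1. Incomplete metalation, or over-oxidation of the very electron-rich phenol during the peroxide treatment, would erode the hydroxylation. The fallback sets out from 1 and avoids organometallic intermediates. Vilsmeier–Haack formylation (POCl3, DMF, 0 °C → rt) should give 2,3,4,6-tetramethoxybenzaldehyde F3. Baeyer–Villiger oxidation (mCPBA, CH2Cl2, rt) should give 2,3,4,6-tetramethoxyphenyl formate F4 by aryl migration. Brief methanolysis (K2CO3 cat., MeOH, rt) should then release the phenol, and the route is rejoined at 4.

Step 3. Slow deprotonation at the doubly buttressed position, or proton return before carboxylation, would leave 5 unchanged. The fallback sets out from 5 and generates the carbanion by halogen–metal exchange in place of C–H deprotonation. Electrophilic bromination (NBS, MeCN, 0 °C) should give 1-bromo-2,3,4,5,6-pentamethoxybenzene F5. Bromine–lithium exchange (n-BuLi, THF, −78 °C) should then form the aryllithium quantitatively, so the route is rejoined at 6, which is carboxylated as in step 3 to give 7.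

**Further compounds**

F1 | step 7 | 2-methoxy-5-[3-oxo-3-(2,3,4,5,6-pentamethoxyphenyl)prop-1-yn-1-yl]phenyl acetate | COc1ccc(C#CC(=O)c2c(OC)c(OC)c(OC)c(OC)c2OC)cc1OC(C)=O
F2 | step 7 | 2-(3-acetoxy-4-methoxyphenyl)-3-iodo-5,6,7,8-tetramethoxy-4H-chromen-4-one | COc1ccc(-c2oc3c(OC)c(OC)c(OC)c(OC)c3c(=O)c2I)cc1OC(C)=O
F3 | step 1 | 2,3,4,6-tetramethoxybenzaldehyde | COc1cc(OC)c(OC)c(OC)c1C=O
F4 | step 1 | 2,3,4,6-tetramethoxyphenyl formate | COc1cc(OC)c(OC)c(OC)c1OC=O
F5 | step 3 | 1-bromo-2,3,4,5,6-pentamethoxybenzene | COc1c(OC)c(OC)c(Br)c(OC)c1OC
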